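**Retrosynthetic overview**
1. The ten-membered carbocycle is closed last, at C9–C10, by Ni/Cr vinylation of a C9 aldehyde with a (Z)-2-bromo enoate; acetylation at C9 and desilylation at C2 finish the target.
2. The bromo enoate (C10, C14) and the C2 oxygen are built on a C1 aldehyde (ozonolysis of the nerol tail) by proline-catalysed aminoxylation and a bromo-Wittig olefination.
3. Key disconnection C7–C8: a 3-(bromomethyl)butenolide is turned by CrCl2 into a polarity-reversed nucleophile at the lactone beta-carbon (homoenolate type) and added to a C8 aldehyde; C8 is then inverted as the angelate is installed.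
4. The butenolide comes from ring-closing metathesis of the 2-(bromomethyl)acrylate of a vinyl carbinol, made by Felkin vinylation of epoxyneral from Sharpless epoxidation of nerol.
5. Ring order: oxirane, then butenolide (which becomes the alpha-methylene gamma-lactone), then the ten-membered ring.

Assumption: atom labels C1–C15 are the germacranolide numbers of the target (C12 lactone carbonyl, C13 methylidene, C14 ester carbon, C15 methyl); the target SMILES corresponds to 2S,4R,5S,6S,7R,8S,9S; angeloyl means (2Z)-2-methylbut-2-enoyl.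

**Route**

Step 1
Reactants: 1 nerol
Product: 2 (2S,3R)-2,3-epoxynerol
Conditions: Ti(OiPr)4 (10 mol%), L-(+)-diethyl tartrate (12 mol%), t-BuOOH, 4 Å MS, CH2Cl2, −20 °C
Reagents that add atoms: tert-butyl hydroperoxide, CC(C)(C)OO
Why: Sharpless asymmetric epoxidation, in which the titanium tartrate complex binds the allylic alcohol and with L-(+)-tartrate delivers oxygen to the face that gives the (2S,3R)-epoxide (C4 R and C5 S of the target), leaving the remote trisubstituted alkene untouched.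

Step 2
Reactants: 2 (2S,3R)-2,3-epoxynerol
Product: 3 (2R,3R)-2,3-epoxyneral
Conditions: IBX, DMSO, rt
Reagents that add atoms: none
Why: IBX oxidation of the primary alcohol is neutral, so the epoxy aldehyde forms without epimerisation at C5 or epoxide opening.

Step 3
Reactants: 3 (2R,3R)-2,3-epoxyneral
Product: 4 (3S,4S,5R)-4,5-epoxy-5,9-dimethyldeca-1,8-dien-3-ol
Conditions: CH2=CHMgBr, THF, −78 °C; aq. NH4Cl
Reagents that add atoms: vinylmagnesium bromide, C=C[Mg]Br
Why: Grignard 1,2-addition under Felkin–Anh control (epoxide C–O bond anti to the incoming vinyl group in non-chelating THF at low temperature) gives the anti epoxy alcohol and so sets C6 as S.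

Step 4
Reactants: 4 (3S,4S,5R)-4,5-epoxy-5,9-dimethyldeca-1,8-dien-3-ol; 5 2-(bromomethyl)acrylic acid
Product: 6 (3S,4S,5R)-4,5-epoxy-5,9-dimethyldeca-1,8-dien-3-yl 2-(bromomethyl)acrylate
Conditions: DCC, DMAP (10 mol%), CH2Cl2, 0 °C
Reagents that add atoms: none
Why: Steglich esterification acylates the hindered secondary alcohol under mild conditions without touching the stereocentres or the allylic bromide.

Step 5
Reactants: 6 (3S,4S,5R)-4,5-epoxy-5,9-dimethyldeca-1,8-dien-3-yl 2-(bromomethyl)acrylate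
Product: 7 (5S)-3-(bromomethyl)-5-[(2S,3R)-3-methyl-3-(4-methylpent-3-enyl)oxiran-2-yl]furan-2(5H)-one
Conditions: second-generation Grubbs catalyst (5 mol%), CH2Cl2, 40 °C, 0.01 M
Reagents that add atoms: none
Why: Ring-closing metathesis between the vinyl group and the 1,1-disubstituted acrylate releases ethylene and forms the butenolide (C7=C11), the trisubstituted alkene being too hindered to compete.

Step 6
Reactants: 7 (5S)-3-(bromomethyl)-5-[(2S,3R)-3-methyl-3-(4-methylpent-3-enyl)oxiran-2-yl]furan-2(5H)-one; 8 (tert-butyldimethylsilyloxy)acetaldehyde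
Product: 9 (4R,5S)-4-[(1R)-2-(tert-butyldimethylsilyloxy)-1-hydroxyethyl]-3-methylidene-5-[(2S,3R)-3-methyl-3-(4-methylpent-3-enyl)oxiran-2-yl]oxolan-2-one
Conditions: CrCl2 (3 equiv), THF, 0 °C to rt; H2O
Reagents that add atoms: none
Why: Nozaki–Hiyama allylation in which CrCl2 turns the allylic bromide into an allyl chromium species, so that C7 (the beta-carbon of the lactone carbonyl) reacts as a homoenolate-type nucleophile with the aldehyde carbon C8, joining two carbons that are both electrophilic by nature; attack anti to the C6 side chain sets C7 (trans lactone), the chair transition state with the ring-locked E allyl unit gives the 7,8-anti carbinol (C8 R), and the double bond moves to the exocyclic C11=C13 position.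

Step 7
Reactants: 9 (4R,5S)-4-[(1R)-2-(tert-butyldimethylsilyloxy)-1-hydroxyethyl]-3-methylidene-5-[(2S,3R)-3-methyl-3-(4-methylpent-3-enyl)oxiran-2-yl]oxolan-2-one; 10 angelic acid
Product: 11 (4R,5S)-4-[(1S)-1-(angeloyloxy)-2-(tert-butyldimethylsilyloxy)ethyl]-3-methylidene-5-[(2S,3R)-3-methyl-3-(4-methylpent-3-enyl)oxiran-2-yl]oxolan-2-one
Conditions: PPh3, DIAD, toluene, 0 °C to rt
Reagents that add atoms: none
Why: Mitsunobu esterification displaces the activated C8 oxygen by angelate with SN2 inversion, converting the 8R alcohol into the 8S angelate required by the target without base that could isomerise angelate to tiglate.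

Step 8
Reactants: 11 (4R,5S)-4-[(1S)-1-(angeloyloxy)-2-(tert-butyldimethylsilyloxy)ethyl]-3-methylidene-5-[(2S,3R)-3-methyl-3-(4-methylpent-3-enyl)oxiran-2-yl]oxolan-2-one
Product: 12 (4R,5S)-4-[(1S)-1-(angeloyloxy)-2-(tert-butyldimethylsilyloxy)ethyl]-3-methylidene-5-[(2S,3R)-3-methyl-3-(3-oxopropyl)oxiran-2-yl]oxolan-2-one
Conditions: O3 (1.0 equiv), pyridine, CH2Cl2, −78 °C; PPh3
Reagents that add atoms: ozone, [O-][O+]=O
Why: Ozonolysis is chemoselective for the electron-rich trisubstituted alkene over the two conjugated, electron-poor alkenes and gives the C1 aldehyde with loss of acetone.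

Step 9
Reactants: 13 methyl (triphenylphosphoranylidene)acetate
Product: 14 methyl bromo(triphenylphosphoranylidene)acetate
Conditions: Br2, CH2Cl2, 0 °C; aq. NaOH
Reagents that add atoms: bromine, BrBr
Why: Electrophilic bromination of the stabilised ylide followed by deprotonation of the phosphonium salt gives the bromo ylide, with no stereocentre involved.

Step 10
Reactants: 12 (4R,5S)-4-[(1S)-1-(angeloyloxy)-2-(tert-butyldimethylsilyloxy)ethyl]-3-methylidene-5-[(2S,3R)-3-methyl-3-(3-oxopropyl)oxiran-2-yl]oxolan-2-one; 14 methyl bromo(triphenylphosphoranylidene)acetate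
Product: 16 methyl (2Z,4S)-4-(anilinooxy)-2-bromo-5-[(2R,3S)-3-{(2S,3R)-3-[(1S)-1-(angeloyloxy)-2-(tert-butyldimethylsilyloxy)ethyl]-4-methylidene-5-oxooxolan-2-yl}-2-methyloxiran-2-yl]pent-2-enoate, via alpha-anilinooxy aldehyde 15 (not isolated)
Conditions: PhNO, D-proline (20 mol%), CHCl3, 4 °C; then 14, CH2Cl2, 0 °C to rt
Reagents that add atoms: nitrosobenzene, O=Nc1ccccc1
Why: Proline-catalysed alpha-aminoxylation (enamine attack on the oxygen of nitrosobenzene, D-proline giving the 2S centre) followed in the same flask by Wittig olefination with the stabilised bromo ylide, which gives the (Z)-2-bromo enoate with C2 trans to the ester.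

Step 11
Reactants: 16 methyl (2Z,4S)-4-(anilinooxy)-2-bromo-5-[(2R,3S)-3-{(2S,3R)-3-[(1S)-1-(angeloyloxy)-2-(tert-butyldimethylsilyloxy)ethyl]-4-methylidene-5-oxooxolan-2-yl}-2-methyloxiran-2-yl]pent-2-enoate
Product: 17 methyl (2Z,4S)-2-bromo-4-hydroxy-5-[(2R,3S)-3-{(2S,3R)-3-[(1S)-1-(angeloyloxy)-2-(tert-butyldimethylsilyloxy)ethyl]-4-methylidene-5-oxooxolan-2-yl}-2-methyloxiran-2-yl]pent-2-enoate
Conditions: Cu(OAc)2 (30 mol%), EtOH, rt
Reagents that add atoms: none
Why: Copper-catalysed N–O bond cleavage unmasks the C2 hydroxyl with retention and leaves the vinyl bromide, epoxide and esters intact.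

Step 12
Reactants: 17 methyl (2Z,4S)-2-bromo-4-hydroxy-5-[(2R,3S)-3-{(2S,3R)-3-[(1S)-1-(angeloyloxy)-2-(tert-butyldimethylsilyloxy)ethyl]-4-methylidene-5-oxooxolan-2-yl}-2-methyloxiran-2-yl]pent-2-enoate
Product: 18 methyl (2Z,4S)-2-bromo-4-(tert-butyldimethylsilyloxy)-5-[(2R,3S)-3-{(2S,3R)-3-[(1S)-1-(angeloyloxy)-2-(tert-butyldimethylsilyloxy)ethyl]-4-methylidene-5-oxooxolan-2-yl}-2-methyloxiran-2-yl]pent-2-enoate
Conditions: TBSOTf, 2,6-lutidine, CH2Cl2, −78 °C
Reagents that add atoms: tert-butyldimethylsilyl trifluoromethanesulfonate, CC(C)(C)[Si](C)(C)OS(=O)(=O)C(F)(F)F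
Why: Silylation with a silyl triflate and a non-nucleophilic base protects the secondary C2 alcohol so that only the C9 oxygen can be acetylated later.

Step 13
Reactants: 18 methyl (2Z,4S)-2-bromo-4-(tert-butyldimethylsilyloxy)-5-[(2R,3S)-3-{(2S,3R)-3-[(1S)-1-(angeloyloxy)-2-(tert-butyldimethylsilyloxy)ethyl]-4-methylidene-5-oxooxolan-2-yl}-2-methyloxiran-2-yl]pent-2-enoate
Product: 19 methyl (2Z,4S)-2-bromo-4-(tert-butyldimethylsilyloxy)-5-[(2R,3S)-3-{(2S,3R)-3-[(1S)-1-(angeloyloxy)-2-hydroxyethyl]-4-methylidene-5-oxooxolan-2-yl}-2-methyloxiran-2-yl]pent-2-enoate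
Conditions: HF·pyridine, pyridine, THF, 0 °C
Reagents that add atoms: none
Why: Buffered fluoride desilylation removes the less hindered primary silyl ether selectively, and the slightly acidic medium suppresses migration of the angelate to the freed C9 oxygen.

Step 14
Reactants: 19 methyl (2Z,4S)-2-bromo-4-(tert-butyldimethylsilyloxy)-5-[(2R,3S)-3-{(2S,3R)-3-[(1S)-1-(angeloyloxy)-2-hydroxyethyl]-4-methylidene-5-oxooxolan-2-yl}-2-methyloxiran-2-yl]pent-2-enoate
Product: 20 methyl (2Z,4S)-2-bromo-4-(tert-butyldimethylsilyloxy)-5-[(2R,3S)-3-{(2S,3S)-3-[(1S)-1-(angeloyloxy)-2-oxoethyl]-4-methylidene-5-oxooxolan-2-yl}-2-methyloxiran-2-yl]pent-2-enoate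
Conditions: IBX, DMSO, rt; used crude
Reagents that add atoms: none
Why: IBX oxidation gives the alpha-acyloxy aldehyde under neutral conditions, so C8 is not epimerised.

Step 15
Reactants: 20 methyl (2Z,4S)-2-bromo-4-(tert-butyldimethylsilyloxy)-5-[(2R,3S)-3-{(2S,3S)-3-[(1S)-1-(angeloyloxy)-2-oxoethyl]-4-methylidene-5-oxooxolan-2-yl}-2-methyloxiran-2-yl]pent-2-enoate
Product: 21 methyl (1(10)E,2S,4R,5S,6S,7R,8S,9S)-8-(angeloyloxy)-2-(tert-butyldimethylsilyloxy)-4,5-epoxy-9-hydroxygermacra-1(10),11(13)-dien-6,12-olid-14-oate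
Conditions: CrCl2 (8 equiv), NiCl2 (5 mol%), DMSO, rt, 2 mM, slow addition; H2O
Reagents that add atoms: none
Why: Nozaki–Hiyama–Kishi macrocyclisation, in which the vinyl bromide becomes a vinyl chromium species with retention of geometry (C2 and C9 cis on C1=C10) and adds to the aldehyde to close the ten-membered ring; C9 is expected to be set by the ring, because with the C9=O bond anti to the C8–O dipole the tether should bring the nucleophile in syn-clinal to C7, which gives the 8,9-syn (9S) carbinol.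

Step 16
Reactants: 21 methyl (1(10)E,2S,4R,5S,6S,7R,8S,9S)-8-(angeloyloxy)-2-(tert-butyldimethylsilyloxy)-4,5-epoxy-9-hydroxygermacra-1(10),11(13)-dien-6,12-olid-14-oate
Product: 22 methyl (1(10)E,2S,4R,5S,6S,7R,8S,9S)-9-acetoxy-8-(angeloyloxy)-2-(tert-butyldimethylsilyloxy)-4,5-epoxygermacra-1(10),11(13)-dien-6,12-olid-14-oate
Conditions: Ac2O, pyridine, DMAP (cat.), CH2Cl2, 0 °C
Reagents that add atoms: acetic anhydride, CC(=O)OC(C)=O
Why: Nucleophile-catalysed acylation esterifies the only free hydroxyl (C9) with retention.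

Step 17
Reactants: 22 methyl (1(10)E,2S,4R,5S,6S,7R,8S,9S)-9-acetoxy-8-(angeloyloxy)-2-(tert-butyldimethylsilyloxy)-4,5-epoxygermacra-1(10),11(13)-dien-6,12-olid-14-oate
Product: 23 methyl (1(10)E,2S,4R,5S,6S,7R,8S,9S)-9-acetoxy-8-(angeloyloxy)-4,5-epoxy-2-hydroxygermacra-1(10),11(13)-dien-6,12-olid-14-oate (CNP0278274.1)
Conditions: HF·pyridine, pyridine, THF, 0 °C to rt
Reagents that add atoms: none
Why: Fluoride desilylation frees the C2 hydroxyl under conditions that spare the epoxide, both esters and the alpha-methylene lactone, and C2–OH cannot lactonise because it is trans to the ester.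

**Compound list**
1 | nerol, (2Z)-3,7-dimethylocta-2,6-dien-1-ol | CC(C)=CCC/C(C)=C\CO | starting material
2 | (2S,3R)-2,3-epoxynerol | CC(C)=CCC[C@@]1(C)O[C@H]1CO | intermediate
3 | (2R,3R)-2,3-epoxyneral | CC(C)=CCC[C@@]1(C)O[C@H]1C=O | intermediate
4 | (3S,4S,5R)-4,5-epoxy-5,9-dimethyldeca-1,8-dien-3-ol | CC(C)=CCC[C@@]1(C)O[C@H]1[C@@H](O)C=C | intermediate
5 | 2-(bromomethyl)acrylic acid | C=C(CBr)C(=O)O | starting material
6 | (3S,4S,5R)-4,5-epoxy-5,9-dimethyldeca-1,8-dien-3-yl 2-(bromomethyl)acrylate | CC(C)=CCC[C@@]1(C)O[C@H]1[C@@H](OC(=O)C(=C)CBr)C=C | intermediate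
7 | (5S)-3-(bromomethyl)-5-[(2S,3R)-3-methyl-3-(4-methylpent-3-enyl)oxiran-2-yl]furan-2(5H)-one | CC(C)=CCC[C@@]1(C)O[C@H]1[C@H]2OC(=O)C(CBr)=C2 | intermediate
8 | (tert-butyldimethylsilyloxy)acetaldehyde | O=CCO[Si](C)(C)C(C)(C)C | starting material
9 | (4R,5S)-4-[(1R)-2-(tert-butyldimethylsilyloxy)-1-hydroxyethyl]-3-methylidene-5-[(2S,3R)-3-methyl-3-(4-methylpent-3-enyl)oxiran-2-yl]oxolan-2-one | C=C1C(=O)O[C@H]([C@@H]2O[C@]2(C)CCC=C(C)C)[C@H]1[C@@H](O)CO[Si](C)(C)C(C)(C)C | intermediate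
10 | angelic acid, (2Z)-2-methylbut-2-enoic acid | C/C=C(/C)C(=O)O | starting material
11 | (4R,5S)-4-[(1S)-1-(angeloyloxy)-2-(tert-butyldimethylsilyloxy)ethyl]-3-methylidene-5-[(2S,3R)-3-methyl-3-(4-methylpent-3-enyl)oxiran-2-yl]oxolan-2-one | C=C1C(=O)O[C@H]([C@@H]2O[C@]2(C)CCC=C(C)C)[C@H]1[C@H](OC(=O)/C(C)=C\C)CO[Si](C)(C)C(C)(C)C | intermediate
12 | (4R,5S)-4-[(1S)-1-(angeloyloxy)-2-(tert-butyldimethylsilyloxy)ethyl]-3-methylidene-5-[(2S,3R)-3-methyl-3-(3-oxopropyl)oxiran-2-yl]oxolan-2-one | C=C1C(=O)O[C@H]([C@@H]2O[C@]2(C)CCC=O)[C@H]1[C@H](OC(=O)/C(C)=C\C)CO[Si](C)(C)C(C)(C)C | intermediate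
13 | methyl (triphenylphosphoranylidene)acetate | COC(=O)C=P(c1ccccc1)(c1ccccc1)c1ccccc1 | starting material
14 | methyl bromo(triphenylphosphoranylidene)acetate | COC(=O)C(Br)=P(c1ccccc1)(c1ccccc1)c1ccccc1 | intermediate
15 | alpha-anilinooxy aldehyde (aldehyde 12 carrying a (2S)-anilinooxy group at C2) | C=C1C(=O)O[C@H]([C@@H]2O[C@]2(C)C[C@H](ONc2ccccc2)C=O)[C@H]1[C@H](OC(=O)/C(C)=C\C)CO[Si](C)(C)C(C)(C)C | intermediate
16 | methyl (2Z,4S)-4-(anilinooxy)-2-bromo-5-[(2R,3S)-3-{(2S,3R)-3-[(1S)-1-(angeloyloxy)-2-(tert-butyldimethylsilyloxy)ethyl]-4-methylidene-5-oxooxolan-2-yl}-2-methyloxiran-2-yl]pent-2-enoate | C=C1C(=O)O[C@H]([C@@H]2O[C@]2(C)C[C@H](ONc2ccccc2)/C=C(\Br)C(=O)OC)[C@H]1[C@H](OC(=O)/C(C)=C\C)CO[Si](C)(C)C(C)(C)C | intermediate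
17 | methyl (2Z,4S)-2-bromo-4-hydroxy-5-[(2R,3S)-3-{(2S,3R)-3-[(1S)-1-(angeloyloxy)-2-(tert-butyldimethylsilyloxy)ethyl]-4-methylidene-5-oxooxolan-2-yl}-2-methyloxiran-2-yl]pent-2-enoate | C=C1C(=O)O[C@H]([C@@H]2O[C@]2(C)C[C@H](O)/C=C(\Br)C(=O)OC)[C@H]1[C@H](OC(=O)/C(C)=C\C)CO[Si](C)(C)C(C)(C)C | intermediate
18 | methyl (2Z,4S)-2-bromo-4-(tert-butyldimethylsilyloxy)-5-[(2R,3S)-3-{(2S,3R)-3-[(1S)-1-(angeloyloxy)-2-(tert-butyldimethylsilyloxy)ethyl]-4-methylidene-5-oxooxolan-2-yl}-2-methyloxiran-2-yl]pent-2-enoate | C=C1C(=O)O[C@H]([C@@H]2O[C@]2(C)C[C@H](O[Si](C)(C)C(C)(C)C)/C=C(\Br)C(=O)OC)[C@H]1[C@H](OC(=O)/C(C)=C\C)CO[Si](C)(C)C(C)(C)C | intermediate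
19 | methyl (2Z,4S)-2-bromo-4-(tert-butyldimethylsilyloxy)-5-[(2R,3S)-3-{(2S,3R)-3-[(1S)-1-(angeloyloxy)-2-hydroxyethyl]-4-methylidene-5-oxooxolan-2-yl}-2-methyloxiran-2-yl]pent-2-enoate | C=C1C(=O)O[C@H]([C@@H]2O[C@]2(C)C[C@H](O[Si](C)(C)C(C)(C)C)/C=C(\Br)C(=O)OC)[C@H]1[C@H](OC(=O)/C(C)=C\C)CO | intermediate
20 | methyl (2Z,4S)-2-bromo-4-(tert-butyldimethylsilyloxy)-5-[(2R,3S)-3-{(2S,3S)-3-[(1S)-1-(angeloyloxy)-2-oxoethyl]-4-methylidene-5-oxooxolan-2-yl}-2-methyloxiran-2-yl]pent-2-enoate | C=C1C(=O)O[C@H]([C@@H]2O[C@]2(C)C[C@H](O[Si](C)(C)C(C)(C)C)/C=C(\Br)C(=O)OC)[C@H]1[C@H](OC(=O)/C(C)=C\C)C=O | intermediate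
21 | methyl (1(10)E,2S,4R,5S,6S,7R,8S,9S)-8-(angeloyloxy)-2-(tert-butyldimethylsilyloxy)-4,5-epoxy-9-hydroxygermacra-1(10),11(13)-dien-6,12-olid-14-oate | C=C1C(=O)O[C@H]2[C@H]1[C@H](OC(=O)/C(C)=C\C)[C@@H](O)/C(C(=O)OC)=C\[C@@H](O[Si](C)(C)C(C)(C)C)C[C@@]1(C)O[C@@H]21 | intermediate
22 | methyl (1(10)E,2S,4R,5S,6S,7R,8S,9S)-9-acetoxy-8-(angeloyloxy)-2-(tert-butyldimethylsilyloxy)-4,5-epoxygermacra-1(10),11(13)-dien-6,12-olid-14-oate | C=C1C(=O)O[C@H]2[C@H]1[C@H](OC(=O)/C(C)=C\C)[C@@H](OC(C)=O)/C(C(=O)OC)=C\[C@@H](O[Si](C)(C)C(C)(C)C)C[C@@]1(C)O[C@@H]21 | intermediate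
23 | methyl (1(10)E,2S,4R,5S,6S,7R,8S,9S)-9-acetoxy-8-(angeloyloxy)-4,5-epoxy-2-hydroxygermacra-1(10),11(13)-dien-6,12-olid-14-oate (CNP0278274.1) | C=C1C(=O)O[C@H]2[C@H]1[C@H](OC(=O)/C(C)=C\C)[C@@H](OC(C)=O)/C(C(=O)OC)=C\[C@@H](O)C[C@@]1(C)O[C@@H]21 | target

**Step count and risks**
Total step count: 17. Longest linear sequence: 16 (steps 1–8 and 10–17, nerol to target); step 9 is a one-step reagent preparation.

Three steps most likely to fail:

Step 6 (key allylation). The risks are Wurtz-type dimerisation, attack through C13 instead of C7, and translactonisation of the chromium alkoxide onto C12. The fallback sets out from 7 and comes back at 9. Bromide 7 is borylated (B2pin2, CuCl 10 mol%, KOtBu, THF, 0 °C) to the allylboronate F1. F1 is heated with aldehyde 8 in toluene at 80 °C. This thermal allylboration goes through the same closed chair transition state without a reducing metal or a basic alkoxide, and aqueous work-up gives 9 with the same 7,8-anti configuration.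

Step 7 (Mitsunobu inversion at the hindered C8 carbinol). The risk is no reaction or elimination. The fallback sets out from 9 and comes back at 11. Alcohol 9 is oxidised (IBX, DMSO) to the C8 ketone F2. Reduction with NaBH4/CeCl3 at −78 °C should follow Felkin–Anh control (hydride anti to the C6–C7 bond) and give the C8 epimer of 9, the 8S alcohol F3. F3 is esterified with retention by the mixed anhydride of angelic acid 10 (2,4,6-trichlorobenzoyl chloride, Et3N, then DMAP, toluene) to give 11.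

Step 15 (macrocyclisation and C9 configuration). Acyclic Felkin–Anh control would favour the C9 epimer, so the ring-based prediction may fail. The fallback sets out from 20 and comes back at 21. Aldehyde 20 is cyclised as before and the 9R alcohol F4 (or the epimer mixture) is oxidised with IBX to the C9 ketone F5. 1,2-Reduction with NaBH4/CeCl3 at −78 °C places hydride anti to the C8–O bond (Felkin–Anh), which for a ketone gives the 8,9-syn alcohol 21.

Further compounds
F1 | step 6 | allylboronate, (5S)-5-[(2S,3R)-3-methyl-3-(4-methylpent-3-enyl)oxiran-2-yl]-3-[(4,4,5,5-tetramethyl-1,3,2-dioxaborolan-2-yl)methyl]furan-2(5H)-one | CC(C)=CCC[C@@]1(C)O[C@H]1[C@H]2OC(=O)C(CB3OC(C)(C)C(C)(C)O3)=C2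
F2 | step 7 | C8 ketone, (4S,5S)-4-[(tert-butyldimethylsilyloxy)acetyl]-3-methylidene-5-[(2S,3R)-3-methyl-3-(4-methylpent-3-enyl)oxiran-2-yl]oxolan-2-one | C=C1C(=O)O[C@H]([C@@H]2O[C@]2(C)CCC=C(C)C)[C@H]1C(=O)CO[Si](C)(C)C(C)(C)C
F3 | step 7 | 8S alcohol (C8 epimer of 9), (4R,5S)-4-[(1S)-2-(tert-butyldimethylsilyloxy)-1-hydroxyethyl]-3-methylidene-5-[(2S,3R)-3-methyl-3-(4-methylpent-3-enyl)oxiran-2-yl]oxolan-2-one | C=C1C(=O)O[C@H]([C@@H]2O[C@]2(C)CCC=C(C)C)[C@H]1[C@H](O)CO[Si](C)(C)C(C)(C)C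
F4 | step 15 | 9R alcohol (C9 epimer of 21, other centres as in 21) | C=C1C(=O)O[C@H]2[C@H]1[C@H](OC(=O)/C(C)=C\C)[C@H](O)/C(C(=O)OC)=C\[C@@H](O[Si](C)(C)C(C)(C)C)C[C@@]1(C)O[C@@H]21
F5 | step 15 | C9 ketone (9-oxo analogue of 21, other centres as in 21) | C=C1C(=O)O[C@H]2[C@H]1[C@H](OC(=O)/C(C)=C\C)C(=O)/C(C(=O)OC)=C\[C@@H](O[Si](C)(C)C(C)(C)C)C[C@@]1(C)O[C@@H]21
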